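The substrate left in a flask is the quick handle here, and the hunch that more partner simply buys more product deserves testing against it.

| flask | substrate | partner | remark | time |
|---|---|---|---|---|
| west | 12 mM | 7.5 mM | run made earlier |  |
| south-east | 12 mM | 34 mM | run made earlier |  |
| east | 12 mM | 110 mM | run made earlier |  |
| red | 12 mM | 10.0 mM |  | 4.0 min |
| green | 12 mM | 30.0 mM |  | 4.0 min |
| ochre | 12 mM | 100 mM |  | 4.0 min |

- west (time / s: product / %, substrate / %): 30.0: 0.6, 89.1; 60.0: 1.2, 80.5; 90.0: 1.9, 72.2; 120: 3.4, 64.1
- south-east (time / s: product / %, substrate / %): 30.0: 0.5, 76.1; 60.0: 2.8, 58.8; 90.0: 5.5, 45.1; 120: 8.4, 35.0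
- east (time / s: product / %, substrate / %): 15.0: 0, 67.9; 40.0: 3.5, 36.3; 80.0: 6.4, 15.6; 120: 7.3, 5.9

(standard deviation of a reading: 0.5 percentage points)

- "hardly changes" means that all values lie within two and a half points (for a concentration: within two and a half percent of the largest)

- amount of product at the end, in percent of the substrate charged for red, green, ochre, in this order
- how the row runs (falls all the way / hardly changes / rises all the way / falls, then rises / rises, then falls)

On a logarithmic scale the substrate left falls nearly straight with time, so an early reading gives each run one loss constant: 0.00362 s⁻¹ for west at 60.0 s and 0.0253 s⁻¹ for east at 40.0 s. A straight line through these against partner stays above zero at no partner, so substrate leaves by two routes, one needing partner and one not. That line gives 9.56 mM as the even-split loading, the partner level at which both routes remove substrate equally.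

The partner-free share, a selectivity, is then the even-split loading divided by itself plus the partner. For east it comes to 8.00%, and east product reads 7.3% at 120 s and is flattening, so the share looks like a ceiling on product. For ochre this reckoning gives about 8.73%. For red the share is 48.9%, but product lags, and west reaches 3.4% at 120 s, so red is late rather than capped.

The forecast reads 12%, 16% and 8.3%, so rises, then falls, its ochre value a little below this reckoning. Its ground: “The partner-dependent route is waste.”

The flasks give 9.57%, 15.5% and 9.49%, so rises, then falls, as forecast.

    substrate → intermediate C (k = 0.00218 s⁻¹)
    partner + intermediate A ⇌ intermediate B (K = 980 L mol⁻¹, k = 0.183 L mol⁻¹ s⁻¹)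
    substrate + partner → intermediate A (k = 0.219 L mol⁻¹ s⁻¹)
    partner + intermediate C ⇌ product (K = 1000 L mol⁻¹, k = 0.402 L mol⁻¹ s⁻¹)

Red, charged with 10.0 mM against the even-split loading of 9.56 mM, began with its two substrate routes at a ratio of 1.0. Reading red at 4.00 min and not at 40.0 min is the largest single effect on its product, which is 9.57% at the earlier time and 28.5% at the later, and at the earlier time intermediate C stands at 24.1%. Ochre, with a partner-free share of 8.73%, has its substrate down to 0.707% at 4.00 min, waiting barely moves its product, and that product stands at 9.68% after 40.0 min.

(The readings were generated by integration with made-up constants.)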